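## Structural features

The target is a 2,3-dihydro-1,4-benzodioxine: a benzene ring (ring A) fused through C4a and C8a to a 1,4-dioxane ring O1–C2–C3–O4. Ring A carries a methoxy group at C5, next to the O4-bearing carbon C4a, and an (E)-prop-1-enyl group at C7. C2 carries a 4-hydroxy-3,5-dimethoxyphenyl ring (ring B) and C3 a methyl group. C2 and C3 are adjacent stereocentres, both R, which places aryl and methyl trans (diequatorial) on the dioxane half-chair. Three points are fragile: the free phenol of ring B, which lies para to the benzylic C2–O1 ether and can open that bond through a quinone methide; the electron-rich propenyl group, which is open to acid, electrophiles, carbenes and geometric isomerisation; and the oxidation-prone oxygenated rings. The real difficulty is to set the two contiguous C–O stereocentres in one absolute sense while placing the aryl-bearing carbon on O1 (flanked by C8–H) and the methyl-bearing carbon on O4 (flanked by the C5 methoxy group) of an unsymmetrical ring A. The key step exploits the fact that O1–C2–C3–O4 is an acetal unit O1–C3–O4 with one carbon, C2, inserted into the O1–C3 bond. A 2-methyl-1,3-benzodioxole already holds C3, its methyl group, both oxygens and ring A, and an aryl carbene supplies C2 with ring B.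

## Logic of the disconnections

15 to 14: the phenolic O–H of 15 is traced back to an aryl ester, cutting the O–C(acyl) bond. The free phenol is the most fragile function and would insert into a carbene O–H-wise, so it is unmasked last. The forward step must deacylate under mild conditions. Only C2 can drift (through the quinone methide), and it drifts towards the trans isomer, so this step also offers a late correction of C2, while C3 cannot be repaired.

14 to 12 and 13: the C7–C(alkenyl) bond is cut. The propenyl group would be cyclopropanated in the carbene step, so it is replaced by a bromide that is inert there and is exchanged afterwards. The gain is a carbene partner without any alkene. The forward coupling must retain the E geometry of 13 and spare the aryl ester.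

12 to 5 and 9 (through 10 and 11): the bonds O1–C2 and C2–C3 are cut, which removes the dioxane ring and both stereocentres at once. It leaves a racemic five-membered acetal and an achiral carbene precursor of similar size. The forward step must deliver the carbene to O1 and not O4, keep the ylide on the catalyst, and control both the face of the oxocarbenium ion and the trans relation. The design is tightened in three places:
- 10 is made with NaH, because an alkoxide base would attack the aryl ester of 9.
- The coupling is run in a solvent without ether oxygen, so that the oxygens of 5 are the only ones offered to the carbene.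
- 5 is used in excess, to outrun carbene dimerisation, and the surplus is recovered.

5 to 3 and 4: the two acetal C–O bonds are cut. The catechol oxygens become O1 and O4 and the acetal carbon becomes C3 with its methyl group. The forward step must close the five-membered acetal faster than the activated ring is C-alkylated. The racemic acetal centre is of no concern.

3 to 1: the aryl C–O bond at the future O1 is traced back to an aryl–CHO bond. 1 has the full 1,2,3,5-pattern of ring A, with bromine para to the future O4 and the methoxy group beside it. The forward step is an oxidative aryl migration that must not over-oxidise the catechol.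

9 to 7 and 8: the C=N bond is cut. The hydrazone is the storable precursor of the diazo compound 11. The condensation must be neutral so that the ester survives.

7 to 6: the O–C(acyl) bond is cut, leading to a commercial aldehyde that already has ring B complete. The acylation must work at a hydroxyl flanked by two methoxy groups.

## Other disconnections considered

Alternative 1: The cut is O4–C3, with the C3 methyl appearing as an iodomethyl group and the propenyl group as a formyl group. In the forward step the O4 phenol of the branched allyl aryl ether A1, 3-{[(1S)-1-[3,5-dimethoxy-4-(methoxymethoxy)phenyl]prop-2-enyl]oxy}-4-hydroxy-5-methoxybenzaldehyde, attacks the internal carbon of the N-iodosuccinimide-activated vinyl group, 6-exo. This would give the iodomethyl benzodioxine aldehyde A2, (2R,3S)-2-[3,5-dimethoxy-4-(methoxymethoxy)phenyl]-3-(iodomethyl)-5-methoxy-2,3-dihydro-1,4-benzodioxine-7-carbaldehyde.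
- In favour: C2 would be set beforehand by asymmetric allylic etherification (for example [Ir(cod)Cl]2 with a chiral phosphoramidite), a reaction class with a strong record, and iodoetherification is an established ring closure. The O1/O4 assignment is fixed by construction.
- Against: C3 has to be induced by C2 through a chair-like 6-exo transition state, which is plausible but not assured. A1 is an allylic, benzylic, para-alkoxyaryl ether that may ionise under iodonium conditions or undergo a [3,3]-shift to C8. Ring A must first be differentiated at its two hydroxyls. Three corrections follow the key step: C–I to C–H, formyl to (E)-propenyl with geometric control, and acid removal of the methoxymethyl group next to a styrene and a benzylic ether.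
- Comparison: structurally it makes one ring bond and one stereocentre in its key step, where step 5 makes two bonds and two stereocentres. Mechanistically it is on firmer ground than step 5, and on absolute configuration and on O1/O4 site control it is the better plan. In step economy it is the weaker plan (about ten to eleven steps against seven), and its acidic final deprotection is a hazard that the base-labile ester of 14 avoids.

Alternative 2: The cuts are C4a–C5 and C8–C8a, so that ring A is built last on a preformed O1–C2–C3–O4 chain held in the dioxanone A3, (5R,6S)-6-[3,5-dimethoxy-4-(methoxymethoxy)phenyl]-5-methyl-1,4-dioxan-2-one. In the forward step the lithium enolate of A3 is C-acylated by the dienoyl chloride A4, (2E,4E)-3-methylhexa-2,4-dienoyl chloride. Excess LiN(i-Pr)2 then deprotonates the methyl group cis to the new ketone, and the carbanion attacks the lactone carbonyl, expels the C2 alkoxide and aromatises to the resorcinol A5, 2-{[(1S,2R)-1-[3,5-dimethoxy-4-(methoxymethoxy)phenyl]-1-hydroxypropan-2-yl]oxy}-5-[(E)-prop-1-enyl]benzene-1,3-diol. Mitsunobu closure of O1–C2 with inversion, methylation of the remaining phenol and removal of the methoxymethyl group would follow.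
- In favour: both stereocentres exist before the key step and come from established asymmetric chemistry. The two hydroxyls of A5 are equivalent, so no O1/O4 question arises. The propenyl group arrives with A4, so no cross-coupling is needed.
- Against: the one-pot annulation stacks C- against O-acylation of an alkoxy enolate, deprotonation of the 3-methyl group in competition with the terminal methyl of the propenyl unit, and a Dieckmann-type attack on a lactone. A3 needs the erythro arrangement, which syn-dihydroxylation of an E-alkene does not deliver directly. A Mitsunobu reaction at an electron-rich benzylic alcohol can leak through a cation, and the end game again finishes with acid.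
- Comparison: structurally it is the more convergent in carbon count for ring A, but it hides no stereochemical simplification. Mechanistically every single event has precedent, while their combination is demanding. On stereocontrol and on site selectivity it is the better plan, and on handling of the propenyl group it is the equal of the chosen plan. On step economy it is the weaker one (ten steps or more).

Alternative 3: The cuts are O4–C4a and O1–C2, with ring A at the cyclohexenone level. In the forward step the Rh2(OAc)4 carbene from the diazodione A6, methyl 4-diazo-3,5-dioxocyclohexane-1-carboxylate, is attacked at C4a by the oxygen of the epoxide A7, 2,6-dimethoxy-4-[(2R,3R)-3-methyloxiran-2-yl]phenyl 2,2-dimethylpropanoate. The benzylic C–O bond opens and the enolate oxygen closes onto C2, giving the dioxene A8, methyl (2R,3R)-2-[4-(2,2-dimethylpropanoyloxy)-3,5-dimethoxyphenyl]-3-methyl-5-oxo-2,3,5,6,7,8-hexahydro-1,4-benzodioxine-7-carboxylate.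
- In favour: C3 would come from a reliable asymmetric epoxidation (Shi epoxidation of an E-alkene). The two carbonyl oxygens of A6 are equivalent, so there is no site question. The catalyst is achiral and cheap, and A6 is a stable, isolable diazo compound, which is easier to handle than 11.
- Against: the configuration at C2 depends on whether the benzylic carbon is substituted with retention (ion pair, needed for the trans-epoxide A7) or inversion, and that is not secure. Carbene-mediated deoxygenation of the epoxide competes. After the key step the carbocycle must be aromatised and O-methylated, and the ester must be reduced and olefinated to the (E)-propenyl group, about five further steps.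
- Comparison: structurally it postpones the aromatic ring, which the chosen plan buys ready-made in 1. Mechanistically it is closer to known carbene chemistry than step 5, and on site selectivity, catalyst cost and diazo handling it is the better plan. On C2 control it is no safer than step 5, and on step economy it is clearly the weaker plan (about eleven to twelve steps).

Key step: step 5

Assumption: one hand of Rh2(PTTL)4 is taken to give the (2R,3R) enantiomer of 12; the sense of induction cannot be predicted, so it is to be established on the first run, and the complex from the appropriate enantiomer of tert-leucine would then be used, with nothing else in the route changed.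

## Route

Step 1
Reactants: 1 5-bromo-2-hydroxy-3-methoxybenzaldehyde
Product: 3 5-bromo-3-methoxybenzene-1,2-diol, via aryl formate 2 (not isolated)
Conditions: 30% aq. H2O2 (1.2 equiv), NaOH (1.1 equiv), H2O, 0 °C to rt, N2; then Na2SO3, HCl to pH 4
Reagents that add atoms: hydrogen peroxide, OO
Why: Dakin oxidation: hydroperoxide adds to the formyl group, the electron-rich ortho-hydroxyaryl group migrates to oxygen to give formate 2, and the base saponifies 2 in the same flask; the aryl bromide and the methyl ether are inert and no stereocentre is involved.

Step 2
Reactants: 3 5-bromo-3-methoxybenzene-1,2-diol; 4 acetaldehyde diethyl acetal (1,1-diethoxyethane)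
Product: 5 rac-6-bromo-4-methoxy-2-methyl-1,3-benzodioxole
Conditions: 4 (3 equiv), p-TsOH·H2O (5 mol %), toluene, 100 °C, slow distillation of EtOH, N2
Reagents that add atoms: none
Why: Acid-catalysed transacetalisation: an oxocarbenium ion from 4 is captured by one phenolic oxygen and, after loss of the second ethanol, by the neighbouring one in a five-membered closure, the equilibrium being pulled by removal of ethanol. The acetal carbon is formed racemic, which is harmless because step 5 erases it.

Step 3
Reactants: 6 4-hydroxy-3,5-dimethoxybenzaldehyde (syringaldehyde)
Product: 7 4-formyl-2,6-dimethoxyphenyl 2,2-dimethylpropanoate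
Conditions: PivCl (1.3 equiv), Et3N (2 equiv), DMAP (10 mol %), CH2Cl2, 0 °C to rt
Reagents that add atoms: pivaloyl chloride, CC(C)(C)C(Cl)=O
Why: DMAP-catalysed O-acylation of the phenol; the acid chloride is reactive enough for a hydroxyl flanked by two methoxy groups and the aldehyde is untouched.

Step 4
Reactants: 7 4-formyl-2,6-dimethoxyphenyl 2,2-dimethylpropanoate; 8 p-toluenesulfonyl hydrazide
Product: 9 2,6-dimethoxy-4-[(E)-(tosylhydrazono)methyl]phenyl 2,2-dimethylpropanoate
Conditions: 8 (1.05 equiv), MeOH, rt; product filtered off
Reagents that add atoms: none
Why: Condensation of the aldehyde with the sulfonyl hydrazide to the N-tosylhydrazone, which should crystallise from methanol as the E isomer; the neutral conditions leave the aryl ester intact.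

Step 5
Reactants: 9 2,6-dimethoxy-4-[(E)-(tosylhydrazono)methyl]phenyl 2,2-dimethylpropanoate; 5 rac-6-bromo-4-methoxy-2-methyl-1,3-benzodioxole
Product: 12 4-[(2R,3R)-7-bromo-5-methoxy-3-methyl-2,3-dihydro-1,4-benzodioxin-2-yl]-2,6-dimethoxyphenyl 2,2-dimethylpropanoate, via sodium tosylhydrazonide 10 (not isolated), via aryldiazomethane 11 (not isolated)
Conditions: NaH (1.05 equiv), THF, 0 °C to rt, then evaporation; 5 (2 equiv), Rh2(PTTL)4 (2 mol %, whichever enantiomer leads to the 2R,3R product), BnEt3NCl (10 mol %), PhCF3, 40 °C
Reagents that add atoms: none
Why: Proposed new method: the donor carbene formed from 11 on Rh2(PTTL)4 should be captured by acetal oxygen O1 of 5 to give a rhodium-associated oxonium ylide, the O1–acetal carbon bond then breaks to an O4-stabilised oxocarbenium ion paired with the rhodium-bound benzylic carbanion, and collapse of this pair forms C2–C3, a net [1,2]-Stevens shift of a very good migrating group. The closest known reaction type is the ring expansion of 1,3-dioxolanes to 1,4-dioxanes by carbenes from diazocarbonyl compounds, which has not been shown with an aryl donor carbene, a benzodioxole or this kind of enantiocontrol. The single ring is closed in the recombination, a 6-endo-trig attack of C2 on the oxocarbenium carbon C3, the O1–C2 bond being already in place from the ylide. C3 is set by the face of the planar oxocarbenium ion that the ligand pocket leaves open, which is why racemic 5 can be used, and C2 is set by the configuration of the catalyst-bound benzylic carbon; because a carbene without a carbonyl group would give a non-stabilised free ylide, rhodium should stay on carbon until C2–C3 forms, and a chair-like collapse with aryl and methyl both pseudo-equatorial gives the trans relation. The step needs site selectivity for O1 over O4: O1 is flanked only by C8–H whereas O4 is screened by the C5 methoxy group, and in the cleavage the bond to the more electron-poor O1 (meta to both OMe and Br) breaks while the more electron-rich O4 carries the charge. It also needs chemoselectivity, which the substrates secure: bromide in place of the propenyl group leaves no alkene to cyclopropanate, the pivalate leaves no O–H bond and tempers the aryl donor, and NaH instead of an alkoxide makes 10 without touching the aryl ester. The absolute sense of induction and the level of trans selectivity are the unproven part.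

Step 6
Reactants: 12 4-[(2R,3R)-7-bromo-5-methoxy-3-methyl-2,3-dihydro-1,4-benzodioxin-2-yl]-2,6-dimethoxyphenyl 2,2-dimethylpropanoate; 13 4,4,5,5-tetramethyl-2-[(E)-prop-1-enyl]-1,3,2-dioxaborolane
Product: 14 2,6-dimethoxy-4-[(2R,3R)-5-methoxy-3-methyl-7-[(E)-prop-1-enyl]-2,3-dihydro-1,4-benzodioxin-2-yl]phenyl 2,2-dimethylpropanoate
Conditions: 13 (1.5 equiv), Pd(dppf)Cl2 (5 mol %), K3PO4 (2 equiv), 1,4-dioxane/H2O 10:1, 80 °C, degassed
Reagents that add atoms: none
Why: Suzuki–Miyaura coupling: zerovalent palladium inserts into the unhindered C7–Br bond and the alkenylboronate transfers the propenyl group with retention of E geometry; the stereocentres are not touched and the doubly ortho-substituted aryl pivalate should survive K3PO4 at this temperature.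

Step 7
Reactants: 14 2,6-dimethoxy-4-[(2R,3R)-5-methoxy-3-methyl-7-[(E)-prop-1-enyl]-2,3-dihydro-1,4-benzodioxin-2-yl]phenyl 2,2-dimethylpropanoate
Product: 15 2,6-dimethoxy-4-[(2R,3R)-5-methoxy-3-methyl-7-[(E)-prop-1-enyl]-2,3-dihydro-1,4-benzodioxin-2-yl]phenol
Conditions: K2CO3 (2 equiv), degassed MeOH, rt (to 40 °C if slow), Ar; then aq. NH4Cl
Reagents that add atoms: none
Why: Methanolysis (transesterification) of the aryl ester by methoxide generated from K2CO3, the aryloxide being a good leaving group. C3 is not epimerisable, and should the phenoxide reversibly open O1–C2 through a para-quinone methide, re-closure is expected to return the more stable trans isomer, which is the target configuration.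

## Compound list

1 | 5-bromo-2-hydroxy-3-methoxybenzaldehyde | O=Cc1cc(Br)cc(OC)c1O | starting material
2 | 5-bromo-2-hydroxy-3-methoxyphenyl formate | O=COc1cc(Br)cc(OC)c1O | intermediate
3 | 5-bromo-3-methoxybenzene-1,2-diol | COc1cc(Br)cc(O)c1O | intermediate
4 | acetaldehyde diethyl acetal (1,1-diethoxyethane) | CC(OCC)OCC | starting material
5 | rac-6-bromo-4-methoxy-2-methyl-1,3-benzodioxole | CC1Oc2cc(Br)cc(OC)c2O1 | intermediate
6 | 4-hydroxy-3,5-dimethoxybenzaldehyde (syringaldehyde) | COc1cc(C=O)cc(OC)c1O | starting material
7 | 4-formyl-2,6-dimethoxyphenyl 2,2-dimethylpropanoate | COc1cc(C=O)cc(OC)c1OC(=O)C(C)(C)C | intermediate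
8 | p-toluenesulfonyl hydrazide | Cc1ccc(cc1)S(=O)(=O)NN | starting material
9 | 2,6-dimethoxy-4-[(E)-(tosylhydrazono)methyl]phenyl 2,2-dimethylpropanoate | Cc1ccc(cc1)S(=O)(=O)N/N=C/c1cc(OC)c(OC(=O)C(C)(C)C)c(OC)c1 | intermediate
10 | sodium salt of 9 (N-sodio tosylhydrazonide) | [Na+].Cc1ccc(cc1)S(=O)(=O)[N-]/N=C/c1cc(OC)c(OC(=O)C(C)(C)C)c(OC)c1 | intermediate
11 | 4-(diazomethyl)-2,6-dimethoxyphenyl 2,2-dimethylpropanoate | [N-]=[N+]=Cc1cc(OC)c(OC(=O)C(C)(C)C)c(OC)c1 | intermediate
12 | 4-[(2R,3R)-7-bromo-5-methoxy-3-methyl-2,3-dihydro-1,4-benzodioxin-2-yl]-2,6-dimethoxyphenyl 2,2-dimethylpropanoate | Brc1cc(OC)c2c(c1)O[C@H](c1cc(OC)c(OC(=O)C(C)(C)C)c(OC)c1)[C@@H](C)O2 | intermediate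
13 | 4,4,5,5-tetramethyl-2-[(E)-prop-1-enyl]-1,3,2-dioxaborolane | C/C=C/B1OC(C)(C)C(C)(C)O1 | starting material
14 | 2,6-dimethoxy-4-[(2R,3R)-5-methoxy-3-methyl-7-[(E)-prop-1-enyl]-2,3-dihydro-1,4-benzodioxin-2-yl]phenyl 2,2-dimethylpropanoate | C/C=C/c1cc(OC)c2c(c1)O[C@H](c1cc(OC)c(OC(=O)C(C)(C)C)c(OC)c1)[C@@H](C)O2 | intermediate
15 | 2,6-dimethoxy-4-[(2R,3R)-5-methoxy-3-methyl-7-[(E)-prop-1-enyl]-2,3-dihydro-1,4-benzodioxin-2-yl]phenol | C/C=C/c1cc(OC)c2c(c1)O[C@H](c1cc(OC)c(O)c(OC)c1)[C@@H](C)O2 | target

## Step count and risk

Total: 7 steps. Longest linear sequence: 5 steps (steps 1, 2, 5, 6, 7, or steps 3, 4, 5, 6, 7).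

**Step 5 (key step).** Most likely to go wrong:
- Ylide formation at O4 instead of O1, leading to the regioisomeric ring expansion, because the steric bias of one methoxy group is modest.
- Loss of catalyst control if the ylide leaves rhodium before the shift, giving poor facial selectivity at C3 and C2.
- Consumption of the carbene by dimerisation or azine formation, or by insertion into the hydridic acetal C–H bond.
- Proton transfer within the ion pair, which opens the ring to a vinyl ether.

Fallback (known chemistry, sets out from 1 and comes back at 12): C3 is taken from the chiral pool and C2 is left to thermodynamic control.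
- Mitsunobu etherification of 1 with (S)-2-hydroxy-N-methoxy-N-methylpropanamide (PPh3, DIAD, THF, 0 °C to rt) proceeds with inversion and should give (2R)-2-(4-bromo-2-formyl-6-methoxyphenoxy)-N-methoxy-N-methylpropanamide F1. The free hydroxyl of 1 is by construction the future O4 and the formyl group the latent O1, so no site question arises.
- Baeyer–Villiger oxidation (mCPBA, CH2Cl2) gives 5-bromo-3-methoxy-2-{[(2R)-1-[methoxy(methyl)amino]-1-oxopropan-2-yl]oxy}phenyl formate F2. NaHCO3 in MeOH cleaves it to (2R)-2-(4-bromo-2-hydroxy-6-methoxyphenoxy)-N-methoxy-N-methylpropanamide F3.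
- Separately, commercial 4-bromo-2,6-dimethoxyphenol is protected (MOMCl, i-Pr2NEt, CH2Cl2) as 5-bromo-1,3-dimethoxy-2-(methoxymethoxy)benzene F4 and converted with Mg in THF into [3,5-dimethoxy-4-(methoxymethoxy)phenyl]magnesium bromide F5.
- F3, deprotonated with NaH, is treated with F5 (THF, −20 to 0 °C) to give (2R)-2-(4-bromo-2-hydroxy-6-methoxyphenoxy)-1-[3,5-dimethoxy-4-(methoxymethoxy)phenyl]propan-1-one F6. This is reduced at once (NaBH4, MeOH, 0 °C) to 5-bromo-2-{[(2R)-1-[3,5-dimethoxy-4-(methoxymethoxy)phenyl]-1-hydroxypropan-2-yl]oxy}-3-methoxyphenol F7, as both C1 epimers.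
- Acid (CF3CO2H, wet CH2Cl2, 0 °C to rt) ionises the benzylic alcohol, the ring-A phenol closes O1–C2 under thermodynamic control to the trans isomer, and the methoxymethyl group is lost. This should give 4-[(2R,3R)-7-bromo-5-methoxy-3-methyl-2,3-dihydro-1,4-benzodioxin-2-yl]-2,6-dimethoxyphenol F8.
- Pivaloylation (PivCl, Et3N, DMAP, CH2Cl2) returns to 12.

**Step 2.** Most likely to go wrong: C-alkylation of the activated catechol ring by the oxocarbenium ion and incomplete closure to the five-membered acetal, with oligomer formation and air oxidation of 3 in the hot acidic medium. Fallback (sets out from 3 and comes back at 5): the acetaldehyde unit is attached under basic conditions first and the oxocarbenium ion is generated only intramolecularly. O-vinylation with vinyl acetate ([Ir(cod)Cl]2, Na2CO3, toluene, 100 °C) should give 4-bromo-2-(ethenyloxy)-6-methoxyphenol F9 together with its isomer 5-bromo-2-(ethenyloxy)-3-methoxyphenol F10. Both close to the same acetal when the neighbouring hydroxyl adds to the vinyl ether under a trace of acid (PPTS, dilute CH2Cl2, rt), which returns to 5.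

**Step 6.** Most likely to go wrong: erosion of the alkene geometry through palladium hydride isomerisation, protodeboronation of the alkenylboronate before transmetalation, and partial hydrolysis of the aryl ester by the aqueous base. Fallback (sets out from 12 and comes back at 14): the three carbons are introduced as an allyl group and the double bond is then moved into conjugation under thermodynamic control. Coupling of 12 with 2-allyl-4,4,5,5-tetramethyl-1,3,2-dioxaborolane (Pd(PPh3)4, CsF, THF, reflux) should give 2,6-dimethoxy-4-[(2R,3R)-5-methoxy-3-methyl-7-(prop-2-enyl)-2,3-dihydro-1,4-benzodioxin-2-yl]phenyl 2,2-dimethylpropanoate F11. Isomerisation (RuHCl(CO)(PPh3)3 cat., toluene, 80 °C) should then favour the conjugated E alkene, which is 14.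

**Step 7.** Most likely to go wrong: slow acyl transfer at the doubly ortho-substituted ester, which forces heating; the phenoxide can then open the O1–C2 bond through the quinone methide, which methanol may capture, and the electron-rich phenoxide can oxidise in air. Fallback (sets out from 14 and comes back at 15): the ester is cleaved reductively instead of by solvolysis, with i-Bu2AlH (3 equiv, CH2Cl2, −78 °C) and a cold quench with aqueous potassium sodium tartrate. No phenoxide is then present in a protic medium above −78 °C, and the alkene and the ethers are inert to the hydride.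

## Further compounds

F1 | step 5 | (2R)-2-(4-bromo-2-formyl-6-methoxyphenoxy)-N-methoxy-N-methylpropanamide | CON(C)C(=O)[C@@H](C)Oc1c(C=O)cc(Br)cc1OC
F2 | step 5 | 5-bromo-3-methoxy-2-{[(2R)-1-[methoxy(methyl)amino]-1-oxopropan-2-yl]oxy}phenyl formate | CON(C)C(=O)[C@@H](C)Oc1c(OC=O)cc(Br)cc1OC
F3 | step 5 | (2R)-2-(4-bromo-2-hydroxy-6-methoxyphenoxy)-N-methoxy-N-methylpropanamide | CON(C)C(=O)[C@@H](C)Oc1c(O)cc(Br)cc1OC
F4 | step 5 | 5-bromo-1,3-dimethoxy-2-(methoxymethoxy)benzene | COCOc1c(OC)cc(Br)cc1OC
F5 | step 5 | [3,5-dimethoxy-4-(methoxymethoxy)phenyl]magnesium bromide | COCOc1c(OC)cc([Mg]Br)cc1OC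
F6 | step 5 | (2R)-2-(4-bromo-2-hydroxy-6-methoxyphenoxy)-1-[3,5-dimethoxy-4-(methoxymethoxy)phenyl]propan-1-one | COCOc1c(OC)cc(cc1OC)C(=O)[C@@H](C)Oc1c(O)cc(Br)cc1OC
F7 | step 5 | 5-bromo-2-{[(2R)-1-[3,5-dimethoxy-4-(methoxymethoxy)phenyl]-1-hydroxypropan-2-yl]oxy}-3-methoxyphenol (both C1 epimers) | COCOc1c(OC)cc(cc1OC)C(O)[C@@H](C)Oc1c(O)cc(Br)cc1OC
F8 | step 5 | 4-[(2R,3R)-7-bromo-5-methoxy-3-methyl-2,3-dihydro-1,4-benzodioxin-2-yl]-2,6-dimethoxyphenol | Brc1cc(OC)c2c(c1)O[C@H](c1cc(OC)c(O)c(OC)c1)[C@@H](C)O2
F9 | step 2 | 4-bromo-2-(ethenyloxy)-6-methoxyphenol | C=COc1cc(Br)cc(OC)c1O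
F10 | step 2 | 5-bromo-2-(ethenyloxy)-3-methoxyphenol | C=COc1c(O)cc(Br)cc1OC
F11 | step 6 | 2,6-dimethoxy-4-[(2R,3R)-5-methoxy-3-methyl-7-(prop-2-enyl)-2,3-dihydro-1,4-benzodioxin-2-yl]phenyl 2,2-dimethylpropanoate | C=CCc1cc(OC)c2c(c1)O[C@H](c1cc(OC)c(OC(=O)C(C)(C)C)c(OC)c1)[C@@H](C)O2
F0 | step 7 | none | none
A1 | alternative 1 | 3-{[(1S)-1-[3,5-dimethoxy-4-(methoxymethoxy)phenyl]prop-2-enyl]oxy}-4-hydroxy-5-methoxybenzaldehyde | O=Cc1cc(OC)c(O)c(c1)O[C@H](c1cc(OC)c(OCOC)c(OC)c1)C=C
A2 | alternative 1 | (2R,3S)-2-[3,5-dimethoxy-4-(methoxymethoxy)phenyl]-3-(iodomethyl)-5-methoxy-2,3-dihydro-1,4-benzodioxine-7-carbaldehyde | O=Cc1cc(OC)c2c(c1)O[C@H](c1cc(OC)c(OCOC)c(OC)c1)[C@@H](CI)O2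
A3 | alternative 2 | (5R,6S)-6-[3,5-dimethoxy-4-(methoxymethoxy)phenyl]-5-methyl-1,4-dioxan-2-one | O=C1CO[C@H](C)[C@H](c2cc(OC)c(OCOC)c(OC)c2)O1
A4 | alternative 2 | (2E,4E)-3-methylhexa-2,4-dienoyl chloride | O=C(Cl)/C=C(\C)/C=C/C
A5 | alternative 2 | 2-{[(1S,2R)-1-[3,5-dimethoxy-4-(methoxymethoxy)phenyl]-1-hydroxypropan-2-yl]oxy}-5-[(E)-prop-1-enyl]benzene-1,3-diol | C/C=C/c1cc(O)c(O[C@H](C)[C@@H](O)c2cc(OC)c(OCOC)c(OC)c2)c(O)c1
A6 | alternative 3 | methyl 4-diazo-3,5-dioxocyclohexane-1-carboxylate | COC(=O)C1CC(=O)C(=[N+]=[N-])C(=O)C1
A7 | alternative 3 | 2,6-dimethoxy-4-[(2R,3R)-3-methyloxiran-2-yl]phenyl 2,2-dimethylpropanoate | C[C@H]1O[C@@H]1c1cc(OC)c(OC(=O)C(C)(C)C)c(OC)c1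
A8 | alternative 3 | methyl (2R,3R)-2-[4-(2,2-dimethylpropanoyloxy)-3,5-dimethoxyphenyl]-3-methyl-5-oxo-2,3,5,6,7,8-hexahydro-1,4-benzodioxine-7-carboxylate | COC(=O)C1CC(=O)C2=C(C1)O[C@H](c1cc(OC)c(OC(=O)C(C)(C)C)c(OC)c1)[C@@H](C)O2
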